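**Retrosynthetic overview**

1. Target 18 ⇐ 17 ⇐ 14: angeloylation of the only free hydroxyl (C3), then removal of three primary TBS ethers.
2. 14 ⇐ 12: both rings come from one epoxy-polyprene cascade on the fully oxygenated acyclic C20 chain. Ring A closes first (C4–C5), ring B second (C10–C9), and C8 ends as the 8(17)-exo-olefin, as in the enzymatic A/B bicyclisation to the copalyl skeleton.
3. 12 ⇐ 10 ⇐ 9: the (3R)-epoxide, the only source of absolute configuration, from Sharpless epoxidation of the (E)-ω-allylic alcohol made by SeO2 oxidation.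
4. 9 ⇐ 8 ⇐ 7 ⇐ 5 ⇐ 1 + 2: the (Z)-butenediol terminus from a propargylic alcohol (trans-hydroalumination/iodination, Stille hydroxymethylation); the chain from farnesyl bromide, propyne and formaldehyde.

Assumption: labdane numbering is used for positions (C3 = ester carbon, C18 = ring CH2OH, C15/C16 = side-chain CH2OH); the SMILES is read as the ent-labdane (3R,4S,5S,9R,10S,13Z) 3-angelate.

**Route**

Step 1
Reactants: 1 (2E,6E)-farnesyl bromide; 2 propyne
Product: 5 (6E,10E)-7,11,15-trimethylhexadeca-6,10,14-trien-2-yn-1-ol, via 1,3-dilithiopropyne 3 (not isolated), via lithium acetylide 4 (not isolated)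
Conditions: 2, n-BuLi (2 equiv), TMEDA, Et2O/hexane, −78 → 0 °C; 1, −78 → 0 °C; (CH2O)n, THF, 0 °C → rt; H2O
Reagents that add atoms: paraformaldehyde (formaldehyde), C=O
Why: 1,3-dilithiopropyne reacts at its sp3 carbon by SN2 displacement of the primary allylic bromide (olefin geometries untouched), leaving acetylide 4, which adds to formaldehyde (dianion alkylation followed by acetylide hydroxymethylation).

Step 2
Reactants: 5 (6E,10E)-7,11,15-trimethylhexadeca-6,10,14-trien-2-yn-1-ol
Product: 7 (2Z,6E,10E)-3-iodo-7,11,15-trimethylhexadeca-2,6,10,14-tetraen-1-ol, via cyclic alkenylalanate 6 (not isolated)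
Conditions: Red-Al, THF, 0 °C → rt; then I2, THF, −78 °C
Reagents that add atoms: iodine, II
Why: hydroxyl-directed trans-hydroalumination delivers hydride to C2 and leaves aluminium on C3 cis to the CH2O group in a five-membered alkoxyalanate, and iodinolysis with retention gives the (Z)-3-iodoallylic alcohol, which fixes the C13=C14 geometry of the target.

Step 3
Reactants: 7 (2Z,6E,10E)-3-iodo-7,11,15-trimethylhexadeca-2,6,10,14-tetraen-1-ol
Product: 8 (2Z)-2-[(3E,7E)-4,8,12-trimethyltrideca-3,7,11-trien-1-yl]but-2-ene-1,4-diol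
Conditions: Bu3SnCH2OH, Pd(PPh3)4 (5 mol%), dioxane, 90 °C
Reagents that add atoms: (tributylstannyl)methanol, OC[Sn](CCCC)(CCCC)CCCC
Why: Stille cross-coupling transfers the hydroxymethyl group to the vinyl iodide with retention of olefin geometry, so the two CH2OH groups end cis.

Step 4
Reactants: 8 (2Z)-2-[(3E,7E)-4,8,12-trimethyltrideca-3,7,11-trien-1-yl]but-2-ene-1,4-diol
Product: 9 (2Z)-1,4-bis[(tert-butyldimethylsilyl)oxy]-2-[(3E,7E)-4,8,12-trimethyltrideca-3,7,11-trien-1-yl]but-2-ene
Conditions: TBSCl, imidazole, DMF, 0 °C → rt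
Reagents that add atoms: tert-butyldimethylsilyl chloride, CC(C)(C)[Si](C)(C)Cl
Why: standard silylation of the two primary allylic alcohols masks them so that the allylic oxidation and the hydroxyl-directed epoxidation address only the other chain end.

Step 5
Reactants: 9 (2Z)-1,4-bis[(tert-butyldimethylsilyl)oxy]-2-[(3E,7E)-4,8,12-trimethyltrideca-3,7,11-trien-1-yl]but-2-ene
Product: 10 (2E,6E,10E,14Z)-16-[(tert-butyldimethylsilyl)oxy]-14-{[(tert-butyldimethylsilyl)oxy]methyl}-2,6,10-trimethylhexadeca-2,6,10,14-tetraen-1-ol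
Conditions: SeO2 (10 mol%), t-BuOOH, salicylic acid (10 mol%), CH2Cl2, 0 °C → rt, stopped at partial conversion
Reagents that add atoms: tert-butyl hydroperoxide, CC(C)(C)OO; selenium dioxide (catalytic oxygen carrier), O=[Se]=O
Why: catalytic SeO2 allylic oxidation (Riley oxidation, ene then [2,3]-shift) attacks the (E)-methyl of the terminal isopropylidene, the least hindered electron-rich olefin, and gives the (E)-allylic alcohol, while C13=C14 is deactivated by two allylic C–O bonds.

Step 6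
Reactants: 10 (2E,6E,10E,14Z)-16-[(tert-butyldimethylsilyl)oxy]-14-{[(tert-butyldimethylsilyl)oxy]methyl}-2,6,10-trimethylhexadeca-2,6,10,14-tetraen-1-ol
Product: 12 (2R,3R)-epoxide of 10 as its tert-butyldimethylsilyl ether, via epoxy alcohol 11 (not isolated)
Conditions: Ti(OiPr)4 (10 mol%), D-(−)-diethyl tartrate (12 mol%), t-BuOOH, 4 Å MS, CH2Cl2, −20 °C; then imidazole, TBSCl, 0 °C → rt
Reagents that add atoms: tert-butyl hydroperoxide, CC(C)(C)OO; tert-butyldimethylsilyl chloride, CC(C)(C)[Si](C)(C)Cl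
Why: Sharpless asymmetric epoxidation touches only the olefin of the free allylic alcohol and with D-(−)-tartrate gives the (2R,3R)-epoxide (its CH carbon becomes C3 of the target, R), and the primary alcohol is silylated in the same flask (in situ derivatisation).

Step 7
Reactants: 12 (2R,3R)-epoxide of 10 as its tert-butyldimethylsilyl ether
Product: 14 (3R,4S,5S,9R,10S,13Z)-15,16,18-tris[(tert-butyldimethylsilyl)oxy]labda-8(17),13-dien-3-ol, via 3-O-trimethylsilyl ether 13 (not isolated)
Conditions: Cp2TiCl2 (20 mol%), Mn dust, TMSCl, 2,4,6-collidine, dry THF, rt, slow addition of 12; then K2CO3, MeOH, rt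
Reagents that add atoms: none
Why: Cp2TiCl opens the epoxide homolytically to the tertiary C4 radical, which closes ring A (6-endo on C5=C10) and then ring B (6-endo on C9=C8) through chair–chair transition states before the C8 radical loses a C17 hydrogen to titanium to give the 8(17)-olefin (titanocene(III)-catalysed epoxypolyprene cyclisation, the radical counterpart of the enzymatic A/B bicyclisation); C3 (R) comes unchanged from the epoxide, the CH2OTBS group takes the equatorial site on C4 (anti to the developing axial C20 methyl), the anti additions across the two (E)-olefins set C5-H, C10-CH3 and C9-H in the trans-decalin array, and ring C should close only slowly because C14 is flanked by two cis silyloxymethyl groups.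

Step 8
Reactants: 14 (3R,4S,5S,9R,10S,13Z)-15,16,18-tris[(tert-butyldimethylsilyl)oxy]labda-8(17),13-dien-3-ol; 15 angelic acid [(2Z)-2-methylbut-2-enoic acid]
Product: 17 (3R,4S,5S,9R,10S,13Z)-15,16,18-tris[(tert-butyldimethylsilyl)oxy]labda-8(17),13-dien-3-yl (2Z)-2-methylbut-2-enoate, via mixed anhydride 16 (not isolated)
Conditions: 15, 2,4,6-trichlorobenzoyl chloride, Et3N, toluene, rt; then 14, toluene, 80 °C
Reagents that add atoms: none
Why: Yamaguchi-type esterification through the 2,4,6-trichlorobenzoyl mixed anhydride acylates the only free hydroxyl (equatorial C3–OH) without a nucleophilic catalyst that would isomerise the (Z)-2-methylbut-2-enoyl group to the tiglate.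

Step 9
Reactants: 17 (3R,4S,5S,9R,10S,13Z)-15,16,18-tris[(tert-butyldimethylsilyl)oxy]labda-8(17),13-dien-3-yl (2Z)-2-methylbut-2-enoate
Product: 18 (3R,4S,5S,9R,10S,13Z)-15,16,18-trihydroxylabda-8(17),13-dien-3-yl (2Z)-2-methylbut-2-enoate (CNP0237954.1)
Conditions: HF·pyridine, pyridine, THF, 0 °C → rt
Reagents that add atoms: none
Why: fluoride-mediated desilylation with buffered HF·pyridine removes the three primary TBS ethers under weakly acidic conditions that neither move the C3 acyl group to the neighbouring C18 hydroxyl nor isomerise the angelate or the exocyclic olefin.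

**Compound list**

1 | (2E,6E)-farnesyl bromide | BrC/C=C(\C)CC/C=C(\C)CCC=C(C)C | starting material
2 | propyne | CC#C | starting material
3 | 1,3-dilithiopropyne | [Li]CC#C[Li] | intermediate (not isolated)
4 | (5E,9E)-6,10,14-trimethylpentadeca-5,9,13-trien-1-yn-1-yllithium | [Li]C#CCC/C=C(\C)CC/C=C(\C)CCC=C(C)C | intermediate (not isolated)
5 | (6E,10E)-7,11,15-trimethylhexadeca-6,10,14-trien-2-yn-1-ol | OCC#CCC/C=C(\C)CC/C=C(\C)CCC=C(C)C | intermediate
6 | sodium cyclic alkoxy(alkenyl)bis(2-methoxyethoxy)aluminate of 5 (Al on C3, cis to CH2O) | [Na+].COCCO[Al-]1(OCCOC)OCC=C1CC/C=C(\C)CC/C=C(\C)CCC=C(C)C | intermediate (not isolated)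
7 | (2Z,6E,10E)-3-iodo-7,11,15-trimethylhexadeca-2,6,10,14-tetraen-1-ol | OC/C=C(\I)CC/C=C(\C)CC/C=C(\C)CCC=C(C)C | intermediate
8 | (2Z)-2-[(3E,7E)-4,8,12-trimethyltrideca-3,7,11-trien-1-yl]but-2-ene-1,4-diol | OC/C=C(\CO)CC/C=C(\C)CC/C=C(\C)CCC=C(C)C | intermediate
9 | (2Z)-1,4-bis[(tert-butyldimethylsilyl)oxy]-2-[(3E,7E)-4,8,12-trimethyltrideca-3,7,11-trien-1-yl]but-2-ene | CC(C)(C)[Si](C)(C)OC/C=C(\CO[Si](C)(C)C(C)(C)C)CC/C=C(\C)CC/C=C(\C)CCC=C(C)C | intermediate
10 | (2E,6E,10E,14Z)-16-[(tert-butyldimethylsilyl)oxy]-14-{[(tert-butyldimethylsilyl)oxy]methyl}-2,6,10-trimethylhexadeca-2,6,10,14-tetraen-1-ol | CC(C)(C)[Si](C)(C)OC/C=C(\CO[Si](C)(C)C(C)(C)C)CC/C=C(\C)CC/C=C(\C)CC/C=C(\C)CO | intermediate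
11 | [(2R,3R)-3-{(3E,7E,11Z)-13-[(tert-butyldimethylsilyl)oxy]-11-{[(tert-butyldimethylsilyl)oxy]methyl}-3,7-dimethyltrideca-3,7,11-trien-1-yl}-2-methyloxiran-2-yl]methanol | CC(C)(C)[Si](C)(C)OC/C=C(\CO[Si](C)(C)C(C)(C)C)CC/C=C(\C)CC/C=C(\C)CC[C@H]1O[C@]1(C)CO | intermediate (not isolated)
12 | tert-butyldimethylsilyl ether of 11 [(2R,3R)-epoxide; all three primary hydroxyls as TBS ethers] | CC(C)(C)[Si](C)(C)OC/C=C(\CO[Si](C)(C)C(C)(C)C)CC/C=C(\C)CC/C=C(\C)CC[C@H]1O[C@]1(C)CO[Si](C)(C)C(C)(C)C | intermediate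
13 | 3-O-trimethylsilyl ether of 14 | C=C1CC[C@H]2[C@@](C)(CC[C@@H](O[Si](C)(C)C)[C@]2(C)CO[Si](C)(C)C(C)(C)C)[C@@H]1CC/C(=C/CO[Si](C)(C)C(C)(C)C)CO[Si](C)(C)C(C)(C)C | intermediate (not isolated)
14 | (3R,4S,5S,9R,10S,13Z)-15,16,18-tris[(tert-butyldimethylsilyl)oxy]labda-8(17),13-dien-3-ol (trans-decalin; 3-OH and 4-CH2OTBS equatorial; 10-CH3 and 4-CH3 axial and cis; 5-H and 9-H on the opposite face) | C=C1CC[C@H]2[C@@](C)(CC[C@@H](O)[C@]2(C)CO[Si](C)(C)C(C)(C)C)[C@@H]1CC/C(=C/CO[Si](C)(C)C(C)(C)C)CO[Si](C)(C)C(C)(C)C | intermediate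
15 | angelic acid, (2Z)-2-methylbut-2-enoic acid | C/C=C(/C)C(=O)O | starting material
16 | (2Z)-2-methylbut-2-enoic 2,4,6-trichlorobenzoic anhydride | C/C=C(/C)C(=O)OC(=O)c1c(Cl)cc(Cl)cc1Cl | intermediate (not isolated)
17 | (3R,4S,5S,9R,10S,13Z)-15,16,18-tris[(tert-butyldimethylsilyl)oxy]labda-8(17),13-dien-3-yl (2Z)-2-methylbut-2-enoate | C=C1CC[C@H]2[C@@](C)(CC[C@@H](OC(=O)/C(C)=C\C)[C@]2(C)CO[Si](C)(C)C(C)(C)C)[C@@H]1CC/C(=C/CO[Si](C)(C)C(C)(C)C)CO[Si](C)(C)C(C)(C)C | intermediate
18 | (3R,4S,5S,9R,10S,13Z)-15,16,18-trihydroxylabda-8(17),13-dien-3-yl (2Z)-2-methylbut-2-enoate (CNP0237954.1) | C=C1CC[C@H]2[C@@](C)(CC[C@@H](OC(=O)/C(C)=C\C)[C@]2(C)CO)[C@@H]1CC/C(=C/CO)CO | target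

**Step count and risks**

Total steps: 9. Longest linear sequence: 9 steps (1 → 18).

Most likely to fail, first: step 7. The C8 radical may add to C13=C14 and give an isocopalane-type tricycle, hydrogen loss may occur at the monocyclic stage, and C4 selectivity may be low because the C4 radical is planar. The fallback leaves the radical manifold and cyclises the same epoxide 12 as a carbocation with MeAlCl2 in CH2Cl2 at −94 °C (or ZrCl4). The epoxide then opens at C4 with inversion, so the (E)-geometry from step 5 places CH2OTBS equatorial stereospecifically. The C13=C14 olefin, with two allylic C–O bonds, is too electron-poor to capture the C8 cation. Proton loss gives 14 with its Δ7 and Δ8 isomers, from which 14 is separated on AgNO3-impregnated silica. This fallback sets out from 12, comes back at 14 and makes no new compound (F0).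

Second: step 5. Expect low conversion, over-oxidation to the enal, or attack at the internal olefins. The fallback sets out from 9 and comes back at 10 by degrading and rebuilding the chain end. NBS in aqueous THF at 0 °C gives the terminal bromohydrin F1, and K2CO3 in MeOH closes it to the racemic terminal epoxide F2. HIO4·2H2O in THF/Et2O at 0 °C cleaves F2 to the trisnor aldehyde F3. Wittig olefination with ethyl 2-(triphenylphosphoranylidene)propanoate in CH2Cl2 gives the ethyl (E)-enoate F4, and DIBAL-H in CH2Cl2 at −78 °C reduces F4 to 10.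

Third: step 8. The C3 hydroxyl is hindered by the neighbouring quaternary C4, and the angelate can isomerise to the tiglate. The fallback sets out from 14 and comes back at 17 by building the angelate on the molecule. Acylation of 14 with 2-[bis(2,2,2-trifluoroethoxy)phosphoryl]propanoic acid (DCC, DMAP, CH2Cl2) gives the phosphonopropionate ester F5. Still–Gennari olefination of F5 with acetaldehyde (KHMDS, 18-crown-6, THF, −78 °C) then forms the (Z)-2-methylbut-2-enoate 17.

**Further compounds**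

F0 | step 7 | none | none
F1 | step 5 | (6E,10E,14Z)-3-bromo-16-[(tert-butyldimethylsilyl)oxy]-14-{[(tert-butyldimethylsilyl)oxy]methyl}-2,6,10-trimethylhexadeca-6,10,14-trien-2-ol (racemic bromohydrin) | CC(C)(C)[Si](C)(C)OC/C=C(\CO[Si](C)(C)C(C)(C)C)CC/C=C(\C)CC/C=C(\C)CCC(Br)C(C)(C)O
F2 | step 5 | racemic terminal epoxide of 9 (2,2-dimethyloxirane terminus) | CC(C)(C)[Si](C)(C)OC/C=C(\CO[Si](C)(C)C(C)(C)C)CC/C=C(\C)CC/C=C(\C)CCC1OC1(C)C
F3 | step 5 | (4E,8E,12Z)-14-[(tert-butyldimethylsilyl)oxy]-12-{[(tert-butyldimethylsilyl)oxy]methyl}-4,8-dimethyltetradeca-4,8,12-trienal | CC(C)(C)[Si](C)(C)OC/C=C(\CO[Si](C)(C)C(C)(C)C)CC/C=C(\C)CC/C=C(\C)CCC=O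
F4 | step 5 | ethyl (2E,6E,10E,14Z)-16-[(tert-butyldimethylsilyl)oxy]-14-{[(tert-butyldimethylsilyl)oxy]methyl}-2,6,10-trimethylhexadeca-2,6,10,14-tetraenoate | CC(C)(C)[Si](C)(C)OC/C=C(\CO[Si](C)(C)C(C)(C)C)CC/C=C(\C)CC/C=C(\C)CC/C=C(\C)C(=O)OCC
F5 | step 8 | 2-[bis(2,2,2-trifluoroethoxy)phosphoryl]propanoate ester of 14 (both epimers at the phosphonate-bearing carbon) | C=C1CC[C@H]2[C@@](C)(CC[C@@H](OC(=O)C(C)P(=O)(OCC(F)(F)F)OCC(F)(F)F)[C@]2(C)CO[Si](C)(C)C(C)(C)C)[C@@H]1CC/C(=C/CO[Si](C)(C)C(C)(C)C)CO[Si](C)(C)C(C)(C)C
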